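## Conventions

- Units: T (top), M (middle), B (bottom), with flavan numbering (T-C4, M-O5 and so on). In each unit ring A is the phloroglucinol-derived ring and ring C the pyran ring; the third ring is called the catechol ring. Ring E is the extra pyran ring between T and M.
- Bn = benzyl; TES = triethylsilyl; TIPS = triisopropylsilyl.
- ArC = 3,4-bis(benzyloxy)phenyl; ArT = 2,4,6-tris(benzyloxy)phenyl.
- Fl = (2S,3R)-3,5,7-tris(benzyloxy)-2-[3,4-bis(benzyloxy)phenyl]chroman-8-yl.
- T-arm = –CH(ArT)–CH(OTES)–C(OMe)2ArC, bound through its first carbon (T-C4, then T-C3, then the ketal carbon T-C2), configured as in 14.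
- M-arm = –CH(Fl)–CH(OTES)–C(OMe)2ArC, bound through M-C4, configured as in 32.
- T-arm(OH) and M-arm(OH) carry OH in place of OTES; T-arm' and M-arm' have, in addition, every benzyl ether as a free hydroxyl.

## Analysis of the target

The target is an A-type proanthocyanidin trimer. Three flavan-3-ol units are joined twice over, T to M and M to B, each time by a C4–C8 bond and a C2–O–C7 ether, so that each junction is a 2,6-dioxabicyclo[3.3.1]nonane ketal and the molecule has eleven rings. There are eight stereocentres: C2, C3 and C4 of T and of M, and C2 and C3 of B. Read from the structure, T is of the ent-catechin type (2,3-trans, 3,4-cis, bridge on the α face), M of the epicatechin type (2,3-cis, 3,4-trans, bridge on the β face), and B is (−)-catechin (2S,3R). In each bicyclic ketal the C2 configuration follows from C4, because the bridge can only be cis; the independent elements are therefore the C3/C4 pairs of T and M and the two centres of B. Ten phenols, three secondary alcohols and two diaryl ketals make the compound sensitive to oxygen and base, and before the ketals are closed the doubly benzylic C4–aryl bonds are acid-labile. The hard part is ring A of M. It is pentasubstituted, carries a stereogenic carbon arm on C4a and on C8, and has three oxygens with three different roles: O1 closes ring C of M, O7 closes ring E, and O5 must stay a free phenol. The strategy rests on this ring (C4a, C5, C6, C7, C8, C8a): a 1,3,5-trioxygenated benzene with carbon substituents on both sides of O1 and one hydrogen at C6. That is the pattern a cyclobutenone and ynol ether benzannulation produces, with each oxygen coming from a different component.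

## Retrosynthetic reasoning

**49 from 48.** The last operation is removal of a pivaloyl group from M-O5. The ester is there only because O5 is the one hub oxygen that must not enter a ketal.

**48 from 47.** Four C–O bonds are cut: T-C2 to O1 of T and to O7 of M, and M-C2 to O1 of M and to O7 of B. Both bicyclic ketals fall back to open-chain dimethyl ketals flanked by free phenols. The cut is made here because the bicyclic ketals are thermodynamic sinks and their C2 configuration is dictated by C4, so no stereocontrol has to be designed. The forward reaction has to choose the right hub oxygen for each ketal carbon. With O5 acylated, M-C2 can use only O1 on the hub, which leaves O7 for T-C2.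

**47 from 44 (through 46 and 45).** These are protecting-group operations: hydrogenolysis of twelve benzyl ethers, fluoride cleavage of the silyl ethers, and acylation of the single free hydroxyl of 44. The gain is that 44 already has its three hub oxygens differentiated: O5 free, O1 and O7 silylated.

**44 from 22 and 39 (key disconnection).** Ring A of M is taken apart at C5–C4a and C8a–C8, with C5–C6 notionally broken and re-formed. This is the only aromatic ring with two carbon arms, so cutting it divides the molecule into two halves of similar size. The oxygens are told apart by origin: the ketene oxygen becomes the free O5–H, the alkyne oxygen the silylated O1, and the cyclobutenone C3 oxygen the silylated O7. C6 keeps its hydrogen because it is the cyclobutenone methylene. The forward reaction must achieve a bimolecular [2+2] between two hindered partners under neutral thermal conditions that leave T-C4 and M-C4 untouched.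

**22 from 21.** The cyclobutenone is opened by a retro-[2+2] that removes a C2 unit from the triple bond of 21. Both halves therefore come from ynol silyl ethers of the same kind, 21 and 39, made by the same chemistry.

**21 from 14, and 39 from 32.** The C≡C–O unit is traced to the acyl carbon of an aldol adduct through alcohol, aldehyde, dibromoalkene, acetylide and ynolate (16 to 20 and 34 to 38). Every one of these reactions takes place at the unhindered chain terminus, away from the congested C3/C4 region.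

**14 from 12 and 4, and 32 from 30 and 4.** The C3–C4 bond of each arm is cut as an aldol bond, which sets both stereocentres at once. In the open chain both arms need the same syn relationship and the same absolute sense. It becomes 3,4-cis in T and 3,4-trans in M only because the hub takes a different role in the two units. One auxiliary, 10, and one aldehyde, 4, therefore serve both arms.

**12 from 5, and 30 from 23.** The aryl–CH2 bond of each arylacetyl imide comes from a palladium-catalysed coupling of an aryl bromide (7, 26) with a zinc ester enolate. The bromides come from benzylated 5 and from benzylated 23, which supplies the two stereocentres of B from the chiral pool.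

**4 from 1.** The aldehyde with the masked ketone next to it comes from acetophenone 2 by α-hydroxylation with concurrent ketalisation (3) and oxidation.

## Alternatives that were turned down

**Alternative 1:** The last ring to be made is ring A of T. The disconnection cuts T-C4a–C8a and unravels the ring into a 3,5-dioxo ester chain on T-C4, masked as a dioxinone, on a substrate in which M and B are already doubly linked and ring E is a methyl ketal. Forward, heating in methanol opens the dioxinone and NaOMe drives a Claisen condensation of C4a onto the ester carbon; enolisation gives A1.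
- For it: ring A of T appears as a free, symmetric triol, so the closure of ring C onto T-C2 has no regiochemical ambiguity and needs no blocking group. On that point it is better than the chosen route, which needs the O5 pivalate.
- Against it: the carbanion required is the least acidic and most hindered one of the chain (C4a, next to the doubly benzylic T-C4), and the same enolates can O-acylate to a 4-hydroxy-2-pyrone. The step makes one ring only and presupposes the hub ring, the M–B ketal and ring E. The poly-carbonyl chain has to be built by several steps on a late, precious intermediate, which makes the sequence linear.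
- Comparison: the chosen route spends its ring-forming step on joining two halves and differentiating the hub oxygens, at the price of one blocking group and a congested union.

**Alternative 2:** Ring E and ring C of M are cut at their C2=C3 double bonds. The precursor carries α-aryl vinyl ethers on O7 and O1 of the hub and 1-arylallyl arms on C8 and C4a. Forward, Mo(N-2,6-iPr2C6H3)(CHCMe2Ph)[OCMe(CF3)2]2 closes both rings by enol ether–olefin metathesis to the bis(4H-chromene) A2.
- For it: two rings form in one neutral operation, the C4 centres are set beforehand and not touched, and no open-chain C2 carbonyl with an epimerisable C3 neighbour ever exists. On this last point it is stronger than the chosen route.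
- Against it: A2 is at the wrong oxidation level at T-C3 and M-C3, so two face-selective oxidations and four C–O bond formations remain, each relying on substrate control from C4. 2-Aryl-4H-chromenes with a doubly benzylic C4–H are prone to oxidation to flavylium ions, which would erase C4. The bulky alkylidene has to engage two 1,1-disubstituted enol ethers next to an oxygen flanked by both arms. Above all, the hub ring must already exist with two stereodefined arms and three differentiated oxygens.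
- Comparison: the benzannulation solves that hub problem by construction and sets C3 by reagent control before the union. Metathesis would be shorter only if the hub came for free.

**Alternative 3:** Only the top ketal is disconnected: T-C3–O and T-C2–O1 are cut, leading back to a ring-E 4H-chromene whose C4 aryl group has a free ortho phenol. Forward, dimethyldioxirane epoxidises the enol ether on the face away from that aryl group and the phenol opens the epoxide at C2, closing ring C of T and giving A3, one hydrogenolysis from the target.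
- For it: T-C2 and T-C3 are set together and stereospecifically from T-C4 under neutral conditions, and anti epoxidation gives the 3,4-cis arrangement that unit T needs. For this unit that is more direct than auxiliary control followed by an acid-driven ketal exchange.
- Against it: it is an end-game and not a plan for the skeleton. The chromene with M and B already doubly linked has to be made first, which is most of the problem. The free phenol and the electron-rich rings compete for the electrophilic oxidant. Trace acid can close the enol ether directly onto the phenol and give the 3-deoxy ketal. The face selectivity rests on one aryl group on a flexible half-chair.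
- Comparison: the chosen route forms both ketals of the molecule in one thermodynamically driven step from centres fixed early, and its convergence keeps the longest linear sequence shorter than a route that ends with this step.

Key step: step 28

## Remarks on the chemistry

- The stereochemistry is taken as drawn; the route is planned for exactly the isomer described in the analysis.
- Ketene is used as a gas stream from pyrolysis of acetone.
- Siloxyalkynes 21 and 39 and cyclobutenone 22 are handled without acidic chromatography and used promptly.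
- Steps 1–3 give aldehyde 4; steps 4–15 give the top-arm cyclobutenone 22; steps 16–27 give the middle-arm alkyne 39; step 28 is the key step; steps 29–33 finish the synthesis.

## Steps

Step 1
Reactants: 1 3',4'-dihydroxyacetophenone
Product: 2 3',4'-bis(benzyloxy)acetophenone
Conditions: BnBr, K2CO3, DMF, 60 °C
Reagents that add atoms: benzyl bromide, BrCc1ccccc1
Why: Williamson etherification of both phenols with K2CO3 as base; the aryl ketone is inert under these conditions.

Step 2
Reactants: 2 3',4'-bis(benzyloxy)acetophenone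
Product: 3 2-[3,4-bis(benzyloxy)phenyl]-2,2-dimethoxyethan-1-ol
Conditions: PhI(OAc)2, KOH, MeOH, 0 °C → rt
Reagents that add atoms: methanol, CO
Why: Hypervalent-iodine α-hydroxylation of a methyl ketone in methanolic KOH: the enolate is iodinated at carbon, methoxide adds to the carbonyl, the alkoxide displaces iodobenzene to give a methoxy epoxide, and methoxide opens it at the acetal carbon. The α-hydroxy dimethyl ketal forms in one flask with the ketone already masked.

Step 3
Reactants: 3 2-[3,4-bis(benzyloxy)phenyl]-2,2-dimethoxyethan-1-ol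
Product: 4 2-[3,4-bis(benzyloxy)phenyl]-2,2-dimethoxyacetaldehyde
Conditions: (COCl)2, DMSO, CH2Cl2, −78 °C; Et3N, −78 → 0 °C
Reagents that add atoms: none
Why: Swern oxidation of a primary alcohol; cold and basic, so the benzylic ketal survives, and the aldehyde has no α-hydrogen to enolise.

Step 4
Reactants: 5 phloroglucinol
Product: 6 1,3,5-tris(benzyloxy)benzene
Conditions: BnBr, K2CO3, DMF, rt → 60 °C
Reagents that add atoms: benzyl bromide, BrCc1ccccc1
Why: Threefold Williamson etherification; C-benzylation of the ambident phloroglucinol anion competes and its products are to be removed by crystallisation, which is acceptable on a cheap first intermediate.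

Step 5
Reactants: 6 1,3,5-tris(benzyloxy)benzene
Product: 7 2-bromo-1,3,5-tris(benzyloxy)benzene
Conditions: NBS (1.0 equiv), CH2Cl2, −78 → 0 °C
Reagents that add atoms: N-bromosuccinimide, O=C1CCC(=O)N1Br
Why: Electrophilic aromatic bromination; the three equivalent positions are each activated by three alkoxy groups, and one equivalent at low temperature should stop at the monobromide because bromine deactivates and shields the ring.

Step 6
Reactants: 7 2-bromo-1,3,5-tris(benzyloxy)benzene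
Product: 8 ethyl 2-[2,4,6-tris(benzyloxy)phenyl]acetate
Conditions: BrZnCH2CO2Et (from BrCH2CO2Et, Zn, THF), Pd(dba)2 (5 mol %), P(t-Bu)3 (5 mol %), THF, rt → 50 °C
Reagents that add atoms: ethyl (bromozincio)acetate, CCOC(=O)C[Zn]Br
Why: Negishi-type α-arylation of an ester with a Reformatsky reagent: oxidative addition of the aryl bromide to zerovalent palladium carrying the bulky electron-rich phosphine, transmetalation from zinc and reductive elimination. The neutral zinc enolate tolerates benzyl ethers and does not arylate twice.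

Step 7
Reactants: 8 ethyl 2-[2,4,6-tris(benzyloxy)phenyl]acetate
Product: 9 2-[2,4,6-tris(benzyloxy)phenyl]acetic acid
Conditions: LiOH, THF–MeOH–H2O, rt; aq. HCl
Reagents that add atoms: lithium hydroxide, [Li+].[OH-]
Why: Saponification of an unhindered ethyl ester; there is no stereocentre to lose at this stage.

Step 8
Reactants: 9 2-[2,4,6-tris(benzyloxy)phenyl]acetic acid; 10 (R)-4-benzyl-2-oxazolidinone
Product: 12 (R)-4-benzyl-3-{2-[2,4,6-tris(benzyloxy)phenyl]acetyl}oxazolidin-2-one, via mixed pivalic anhydride 11 (not isolated)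
Conditions: t-BuCOCl, Et3N, THF, −20 °C; then LiCl, 10, rt
Reagents that add atoms: none
Why: N-acylation of the oxazolidinone through the mixed pivalic anhydride, with LiCl and Et3N activating the carbamate N–H; attack occurs at the less hindered arylacetyl carbonyl.

Step 9
Reactants: 12 (R)-4-benzyl-3-{2-[2,4,6-tris(benzyloxy)phenyl]acetyl}oxazolidin-2-one; 4 2-[3,4-bis(benzyloxy)phenyl]-2,2-dimethoxyacetaldehyde
Product: 14 (R)-4-benzyl-3-{(2R,3R)-4-ArC-3-hydroxy-4,4-dimethoxy-2-ArT-butanoyl}oxazolidin-2-one, via dibutylboron Z-enolate 13 (not isolated)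
Conditions: Bu2BOTf, i-Pr2NEt, CH2Cl2, −78 → 0 °C; 4, −78 → 0 °C; pH 7 buffer, MeOH, H2O2, 0 °C
Reagents that add atoms: none
Why: Evans syn-aldol reaction: soft enolisation gives the Z boron enolate, which reacts through a closed chair transition state with the aldehyde approaching the enolate face opposite the auxiliary benzyl group. The (R)-auxiliary sets T-C4 and T-C3 as (2R,3R), the syn relationship that becomes 3,4-cis in unit T. The aldehyde cannot enolise, and a slight excess of amine keeps the boron triflate from ionising the ketal.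

Step 10
Reactants: 14 (R)-4-benzyl-3-{(2R,3R)-4-ArC-3-hydroxy-4,4-dimethoxy-2-ArT-butanoyl}oxazolidin-2-one
Product: 15 (R)-4-benzyl-3-{(2R,3R)-4-ArC-4,4-dimethoxy-3-(triethylsilyloxy)-2-ArT-butanoyl}oxazolidin-2-one
Conditions: Et3SiOTf, 2,6-lutidine, CH2Cl2, −78 → 0 °C
Reagents that add atoms: triethylsilyl triflate, CC[Si](CC)(CC)OS(=O)(=O)C(F)(F)F
Why: Silylation of a hindered secondary alcohol with a silyl triflate and a hindered pyridine base. It blocks retro-aldol cleavage, protects the hydroxyl from the organolithium and ketene chemistry that follows, and is cleavable by fluoride without the benzyl cation that a benzylation would release next to the electron-rich rings.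

Step 11
Reactants: 15 (R)-4-benzyl-3-{(2R,3R)-4-ArC-4,4-dimethoxy-3-(triethylsilyloxy)-2-ArT-butanoyl}oxazolidin-2-one
Product: 16 (2S,3R)-4-ArC-4,4-dimethoxy-3-(triethylsilyloxy)-2-ArT-butan-1-ol
Conditions: LiBH4, MeOH (1 equiv), THF, 0 °C
Reagents that add atoms: none
Why: Reductive removal of the auxiliary: the small hydride attacks the exocyclic imide carbonyl and the aldehyde formed is reduced on to the primary alcohol. The stereocentres are untouched (the descriptor at C2 changes by priority only) and 10 is recovered.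

Step 12
Reactants: 16 (2S,3R)-4-ArC-4,4-dimethoxy-3-(triethylsilyloxy)-2-ArT-butan-1-ol
Product: 17 (2R,3R)-4-ArC-4,4-dimethoxy-3-(triethylsilyloxy)-2-ArT-butanal
Conditions: Dess–Martin periodinane, NaHCO3, CH2Cl2, 0 °C → rt
Reagents that add atoms: none
Why: Dess–Martin oxidation under bicarbonate buffering, without strong acid or base. The ortho,ortho-disubstituted aryl ring is twisted out of conjugation with the enol, which should slow epimerisation at T-C4, and the aldehyde is used at once.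

Step 13
Reactants: 17 (2R,3R)-4-ArC-4,4-dimethoxy-3-(triethylsilyloxy)-2-ArT-butanal
Product: 18 (3R,4R)-5-ArC-1,1-dibromo-5,5-dimethoxy-4-(triethylsilyloxy)-3-ArT-pent-1-ene
Conditions: CBr4, PPh3, 2,6-lutidine, CH2Cl2, 0 °C
Reagents that add atoms: carbon tetrabromide, BrC(Br)(Br)Br
Why: First stage of the Corey–Fuchs sequence: Wittig reaction of the aldehyde with the dibromomethylene ylide formed from CBr4 and PPh3. 2,6-Lutidine buffers the acidic phosphorus by-products so that the ketal, the silyl ether and the α-stereocentre survive.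

Step 14
Reactants: 18 (3R,4R)-5-ArC-1,1-dibromo-5,5-dimethoxy-4-(triethylsilyloxy)-3-ArT-pent-1-ene
Product: 21 (3R,4R)-5-ArC-5,5-dimethoxy-4-(triethylsilyloxy)-3-ArT-1-(triisopropylsilyloxy)pent-1-yne, via lithium acetylide 19 (not isolated), via lithium ynolate 20 (not isolated)
Conditions: n-BuLi (2.1 equiv), THF, −78 °C; LiOOt-Bu (from t-BuOOH, LiN(SiMe3)2), −78 → 0 °C; i-Pr3SiOTf, −78 °C
Reagents that add atoms: lithium tert-butyl peroxide, [Li+].[O-]OC(C)(C)C; triisopropylsilyl triflate, CC(C)[Si](C(C)C)(C(C)C)OS(=O)(=O)C(F)(F)F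
Why: Second stage of the Corey–Fuchs sequence (Br/Li exchange, Fritsch–Buttenberg–Wiechell 1,2-shift, deprotonation) gives the lithium acetylide. Oxygen transfer from lithium tert-butyl peroxide gives the ynolate, which the bulky silyl triflate traps on oxygen; this is the known route from alkynyllithiums to triisopropylsilyl ynol ethers. The propargylic C–H is not acidic enough to be touched once the acetylide has formed.

Step 15
Reactants: 21 (3R,4R)-5-ArC-5,5-dimethoxy-4-(triethylsilyloxy)-3-ArT-1-(triisopropylsilyloxy)pent-1-yne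
Product: 22 2-(T-arm)-3-(triisopropylsilyloxy)cyclobut-2-en-1-one
Conditions: ketene (gas, excess), CH2Cl2, 0 °C → rt
Reagents that add atoms: ketene, C=C=O
Why: [2+2] cycloaddition of ketene with an ynol silyl ether: the alkyne carbon remote from oxygen is the nucleophile and bonds to the ketene carbonyl carbon, so the arm ends up on C2 and the siloxy group on C3 of the cyclobutenone. No stereocentre is formed and T-C4 is not involved.

Step 16
Reactants: 23 (−)-catechin
Product: 24 5,7,3',4'-tetra-O-benzyl-(−)-catechin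
Conditions: BnBr, K2CO3, DMF, 0 °C → rt
Reagents that add atoms: benzyl bromide, BrCc1ccccc1
Why: Williamson etherification of the four phenols with the weak base K2CO3, which leaves the secondary alcohol free and avoids the ring-opening epimerisation at C2 that stronger bases cause in free catechins.

Step 17
Reactants: 24 5,7,3',4'-tetra-O-benzyl-(−)-catechin
Product: 25 3,5,7,3',4'-penta-O-benzyl-(−)-catechin
Conditions: NaH, BnBr, Bu4NI (cat.), DMF, 0 °C → rt
Reagents that add atoms: benzyl bromide, BrCc1ccccc1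
Why: Williamson etherification of the remaining secondary alcohol; all phenols are already capped, so C2 is no longer base-labile.

Step 18
Reactants: 25 3,5,7,3',4'-penta-O-benzyl-(−)-catechin
Product: 26 8-bromo-3,5,7,3',4'-penta-O-benzyl-(−)-catechin
Conditions: NBS (1.0 equiv), CH2Cl2, −78 °C → rt
Reagents that add atoms: N-bromosuccinimide, O=C1CCC(=O)N1Br
Why: Electrophilic bromination of ring A; in 5,7-dialkoxyflavans C8 (ortho to O1 and O7, para to O5) is brominated in preference to C6, and one equivalent at low temperature should stop at the monobromide.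

Step 19
Reactants: 26 8-bromo-3,5,7,3',4'-penta-O-benzyl-(−)-catechin
Product: 27 ethyl 2-Fl-acetate
Conditions: BrZnCH2CO2Et (from BrCH2CO2Et, Zn, THF), Pd(dba)2 (5 mol %), P(t-Bu)3 (5 mol %), THF, 50 °C
Reagents that add atoms: ethyl (bromozincio)acetate, CCOC(=O)C[Zn]Br
Why: The same Negishi-type α-arylation with a Reformatsky reagent as in step 6; C8 is flanked by two oxygen substituents, which is why the bulky monophosphine and gentle warming are used.

Step 20
Reactants: 27 ethyl 2-Fl-acetate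
Product: 28 2-Fl-acetic acid
Conditions: LiOH, THF–MeOH–H2O, rt; aq. HCl
Reagents that add atoms: lithium hydroxide, [Li+].[OH-]
Why: Saponification as in step 7; the flavan stereocentres are not base-labile once all phenols are etherified.

Step 21
Reactants: 28 2-Fl-acetic acid; 10 (R)-4-benzyl-2-oxazolidinone
Product: 30 (R)-4-benzyl-3-(2-Fl-acetyl)oxazolidin-2-one, via mixed pivalic anhydride 29 (not isolated)
Conditions: t-BuCOCl, Et3N, THF, −20 °C; then LiCl, 10, rt
Reagents that add atoms: none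
Why: N-acylation through the mixed pivalic anhydride as in step 8.

Step 22
Reactants: 30 (R)-4-benzyl-3-(2-Fl-acetyl)oxazolidin-2-one; 4 2-[3,4-bis(benzyloxy)phenyl]-2,2-dimethoxyacetaldehyde
Product: 32 (R)-4-benzyl-3-{(2R,3R)-4-ArC-3-hydroxy-4,4-dimethoxy-2-Fl-butanoyl}oxazolidin-2-one, via dibutylboron Z-enolate 31 (not isolated)
Conditions: Bu2BOTf, i-Pr2NEt, CH2Cl2, −78 → 0 °C; 4, −78 → 0 °C; pH 7 buffer, MeOH, H2O2, 0 °C
Reagents that add atoms: none
Why: Evans syn-aldol reaction as in step 9. The flavan stereocentres are remote, so the (R)-auxiliary controls the outcome and sets M-C4 and M-C3 as (2R,3R). The same syn relationship becomes 3,4-trans in unit M because here the hub ring, and not the aryl group on C4, will be ring A of the unit.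

Step 23
Reactants: 32 (R)-4-benzyl-3-{(2R,3R)-4-ArC-3-hydroxy-4,4-dimethoxy-2-Fl-butanoyl}oxazolidin-2-one
Product: 33 (R)-4-benzyl-3-{(2R,3R)-4-ArC-4,4-dimethoxy-3-(triethylsilyloxy)-2-Fl-butanoyl}oxazolidin-2-one
Conditions: Et3SiOTf, 2,6-lutidine, CH2Cl2, −78 → 0 °C
Reagents that add atoms: triethylsilyl triflate, CC[Si](CC)(CC)OS(=O)(=O)C(F)(F)F
Why: Silylation of the hindered aldol hydroxyl as in step 10.

Step 24
Reactants: 33 (R)-4-benzyl-3-{(2R,3R)-4-ArC-4,4-dimethoxy-3-(triethylsilyloxy)-2-Fl-butanoyl}oxazolidin-2-one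
Product: 34 (2S,3R)-4-ArC-4,4-dimethoxy-3-(triethylsilyloxy)-2-Fl-butan-1-ol
Conditions: LiBH4, MeOH (1 equiv), THF, 0 °C
Reagents that add atoms: none
Why: Reductive removal of the auxiliary as in step 11; 10 is recovered.

Step 25
Reactants: 34 (2S,3R)-4-ArC-4,4-dimethoxy-3-(triethylsilyloxy)-2-Fl-butan-1-ol
Product: 35 (2R,3R)-4-ArC-4,4-dimethoxy-3-(triethylsilyloxy)-2-Fl-butanal
Conditions: Dess–Martin periodinane, NaHCO3, CH2Cl2, 0 °C → rt
Reagents that add atoms: none
Why: Buffered Dess–Martin oxidation as in step 12; the aldehyde is used at once.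

Step 26
Reactants: 35 (2R,3R)-4-ArC-4,4-dimethoxy-3-(triethylsilyloxy)-2-Fl-butanal
Product: 36 (3R,4R)-5-ArC-1,1-dibromo-5,5-dimethoxy-4-(triethylsilyloxy)-3-Fl-pent-1-ene
Conditions: CBr4, PPh3, 2,6-lutidine, CH2Cl2, 0 °C
Reagents that add atoms: carbon tetrabromide, BrC(Br)(Br)Br
Why: Corey–Fuchs dibromo-olefination (Wittig reaction with the dibromomethylene ylide) as in step 13.

Step 27
Reactants: 36 (3R,4R)-5-ArC-1,1-dibromo-5,5-dimethoxy-4-(triethylsilyloxy)-3-Fl-pent-1-ene
Product: 39 (3R,4R)-5-ArC-5,5-dimethoxy-4-(triethylsilyloxy)-3-Fl-1-(triisopropylsilyloxy)pent-1-yne, via lithium acetylide 37 (not isolated), via lithium ynolate 38 (not isolated)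
Conditions: n-BuLi (2.1 equiv), THF, −78 °C; LiOOt-Bu (from t-BuOOH, LiN(SiMe3)2), −78 → 0 °C; i-Pr3SiOTf, −78 °C
Reagents that add atoms: lithium tert-butyl peroxide, [Li+].[O-]OC(C)(C)C; triisopropylsilyl triflate, CC(C)[Si](C(C)C)(C(C)C)OS(=O)(=O)C(F)(F)F
Why: Fritsch–Buttenberg–Wiechell formation of the acetylide, oxygen transfer to the ynolate and O-silylation as in step 14.

Step 28
Reactants: 22 2-(T-arm)-3-(triisopropylsilyloxy)cyclobut-2-en-1-one; 39 (3R,4R)-5-ArC-5,5-dimethoxy-4-(triethylsilyloxy)-3-Fl-1-(triisopropylsilyloxy)pent-1-yne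
Product: 44 2-(M-arm)-4-(T-arm)-3,5-bis(triisopropylsilyloxy)phenol, via vinylketene 40 (not isolated), via 4-vinylcyclobutenone 41 (not isolated), via dienylketene 42 (not isolated), via cyclohexa-2,4-dienone 43 (not isolated)
Conditions: toluene, 80 → 110 °C, 22 added slowly to 39 (1.2 equiv), Ar
Reagents that add atoms: none
Why: Danheiser benzannulation in its cyclobutenone and siloxyalkyne form. Heat opens 22 by a reversible 4π electrocyclic ring opening to the vinylketene 40; the ynol silyl ether 39 adds to the ketene C=C in a polar [2+2] in which its carbon remote from oxygen attacks the ketene carbonyl carbon, giving the 4-vinylcyclobutenone 41. A second 4π opening breaks the bond between the former ketene carbon and the quaternary carbon and gives the dienylketene 42, which closes the one new ring, ring A of M, by thermal disrotatory 6π electrocyclisation (C5–C6) to the dienone 43; tautomerisation gives the phenol 44. The ketene carbon becomes C5 with a free hydroxyl, the alkyne carbons become C4a and C8a with silylated O1, and cyclobutenone C2, C3 and C4 become C8, C7 with silylated O7, and C6. No stereocentre is formed, since the quaternary carbon of 41 is transient. The step needs regioselectivity in the [2+2], which the polarisation of the ynol ether against the ketene secures. It also needs the cross reaction to win over ketene recyclisation and O-acylation of 44, which is helped by keeping 39 in excess and 22 dilute. T-C4 and M-C4 are not α to a carbonyl in any intermediate and should survive the neutral, aprotic conditions.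

Step 29
Reactants: 44 2-(M-arm)-4-(T-arm)-3,5-bis(triisopropylsilyloxy)phenol
Product: 45 2-(M-arm)-4-(T-arm)-3,5-bis(triisopropylsilyloxy)phenyl pivalate
Conditions: t-BuCOCl, Et3N, DMAP (cat.), CH2Cl2, 0 °C → rt
Reagents that add atoms: pivaloyl chloride, CC(C)(C)C(=O)Cl
Why: Acylation of the only free hydroxyl, M-O5. The pivalate survives fluoride, hydrogenolysis and mild acid and is too hindered to migrate; its task is to keep O5 out of the ketalisation.

Step 30
Reactants: 45 2-(M-arm)-4-(T-arm)-3,5-bis(triisopropylsilyloxy)phenyl pivalate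
Product: 46 3,5-dihydroxy-2-[M-arm(OH)]-4-[T-arm(OH)]phenyl pivalate
Conditions: Bu4NF, AcOH (1:1), THF, 0 °C → rt
Reagents that add atoms: none
Why: Fluoride-induced desilylation: the aryl silyl ethers are cleaved fastest and the secondary triethylsilyl ethers follow. Acetic acid keeps phenoxide and alkoxide concentrations low so that the pivalate is neither cleaved nor transferred.

Step 31
Reactants: 46 3,5-dihydroxy-2-[M-arm(OH)]-4-[T-arm(OH)]phenyl pivalate
Product: 47 3,5-dihydroxy-2-(M-arm')-4-(T-arm')phenyl pivalate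
Conditions: H2 (1 atm), Pd(OH)2/C, THF–MeOH, rt
Reagents that add atoms: none
Why: Hydrogenolysis of eleven aryl and one alkyl benzyl ether under neutral conditions. The hindered, unprotonated dimethyl ketals and the aryl pivalate are not expected to react, and a ketal that starts to close onto a freed phenol only anticipates step 32.

Step 32
Reactants: 47 3,5-dihydroxy-2-(M-arm')-4-(T-arm')phenyl pivalate
Product: 48 5-O-pivaloyl derivative of the target (pivalate on O5 of unit M)
Conditions: PPTS (cat.), 5 Å MS, MeCN–THF, rt → 40 °C, Ar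
Reagents that add atoms: none
Why: Acid-catalysed ketal exchange: each dimethyl ketal ionises to an oxocarbenium ion stabilised by its para-hydroxyphenyl group and is captured twice by flanking phenols, each time closing a six-membered ring, so that two 2,6-dioxabicyclo[3.3.1]nonane units form. T-C2 and M-C2 become stereocentres whose configuration is dictated by T-C4 and M-C4, because the bicycle can only be bridged cis. With O5 acylated, M-C2 can use only O1 on the hub together with O7 of unit B, which leaves hub O7 and an ortho oxygen of the symmetric ring A of T for T-C2; the sieves take up methanol and drive the exchange to the doubly closed product.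

Step 33
Reactants: 48 5-O-pivaloyl derivative of the target
Product: 49 the target, CNP0276052.6
Conditions: K2CO3, degassed MeOH, 0 °C → rt, Ar; then AcOH
Reagents that add atoms: none
Why: Base-mediated transesterification of the aryl pivalate to methyl pivalate, run short, cold and oxygen-free to spare the polyphenol; the bicyclic ketals are stable to carbonate.

## Compound list

1 | 3',4'-dihydroxyacetophenone | CC(=O)c1ccc(O)c(O)c1 | starting material
2 | 3',4'-bis(benzyloxy)acetophenone | CC(=O)c1ccc(OCc2ccccc2)c(OCc2ccccc2)c1 | intermediate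
3 | 2-[3,4-bis(benzyloxy)phenyl]-2,2-dimethoxyethan-1-ol | OCC(OC)(OC)c1ccc(OCc2ccccc2)c(OCc2ccccc2)c1 | intermediate
4 | 2-[3,4-bis(benzyloxy)phenyl]-2,2-dimethoxyacetaldehyde | O=CC(OC)(OC)c1ccc(OCc2ccccc2)c(OCc2ccccc2)c1 | intermediate
5 | phloroglucinol | Oc1cc(O)cc(O)c1 | starting material
6 | 1,3,5-tris(benzyloxy)benzene | c1ccccc1COc1cc(OCc2ccccc2)cc(OCc2ccccc2)c1 | intermediate
7 | 2-bromo-1,3,5-tris(benzyloxy)benzene | Brc1c(OCc2ccccc2)cc(OCc2ccccc2)cc1OCc1ccccc1 | intermediate
8 | ethyl 2-[2,4,6-tris(benzyloxy)phenyl]acetate | CCOC(=O)Cc1c(OCc2ccccc2)cc(OCc2ccccc2)cc1OCc1ccccc1 | intermediate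
9 | 2-[2,4,6-tris(benzyloxy)phenyl]acetic acid | OC(=O)Cc1c(OCc2ccccc2)cc(OCc2ccccc2)cc1OCc1ccccc1 | intermediate
10 | (R)-4-benzyl-2-oxazolidinone | O=C1OC[C@@H](Cc2ccccc2)N1 | starting material
11 | 2-[2,4,6-tris(benzyloxy)phenyl]acetic pivalic anhydride | CC(C)(C)C(=O)OC(=O)Cc1c(OCc2ccccc2)cc(OCc2ccccc2)cc1OCc1ccccc1 | intermediate, not isolated
12 | (R)-4-benzyl-3-{2-[2,4,6-tris(benzyloxy)phenyl]acetyl}oxazolidin-2-one | O=C(Cc1c(OCc2ccccc2)cc(OCc2ccccc2)cc1OCc1ccccc1)N1[C@H](Cc2ccccc2)COC1=O | intermediate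
13 | dibutylboron Z-enolate of 12 | CCCCB(CCCC)O/C(=C\c1c(OCc2ccccc2)cc(OCc2ccccc2)cc1OCc1ccccc1)N1[C@H](Cc2ccccc2)COC1=O | intermediate, not isolated
14 | (R)-4-benzyl-3-{(2R,3R)-4-ArC-3-hydroxy-4,4-dimethoxy-2-ArT-butanoyl}oxazolidin-2-one | O=C(N1[C@H](Cc2ccccc2)COC1=O)[C@H](c1c(OCc2ccccc2)cc(OCc2ccccc2)cc1OCc1ccccc1)[C@@H](O)C(OC)(OC)c1ccc(OCc2ccccc2)c(OCc2ccccc2)c1 | intermediate
15 | triethylsilyl ether of 14 | O=C(N1[C@H](Cc2ccccc2)COC1=O)[C@H](c1c(OCc2ccccc2)cc(OCc2ccccc2)cc1OCc1ccccc1)[C@@H](O[Si](CC)(CC)CC)C(OC)(OC)c1ccc(OCc2ccccc2)c(OCc2ccccc2)c1 | intermediate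
16 | (2S,3R)-4-ArC-4,4-dimethoxy-3-(triethylsilyloxy)-2-ArT-butan-1-ol | OC[C@H](c1c(OCc2ccccc2)cc(OCc2ccccc2)cc1OCc1ccccc1)[C@@H](O[Si](CC)(CC)CC)C(OC)(OC)c1ccc(OCc2ccccc2)c(OCc2ccccc2)c1 | intermediate
17 | (2R,3R)-4-ArC-4,4-dimethoxy-3-(triethylsilyloxy)-2-ArT-butanal | O=C[C@H](c1c(OCc2ccccc2)cc(OCc2ccccc2)cc1OCc1ccccc1)[C@@H](O[Si](CC)(CC)CC)C(OC)(OC)c1ccc(OCc2ccccc2)c(OCc2ccccc2)c1 | intermediate
18 | (3R,4R)-5-ArC-1,1-dibromo-5,5-dimethoxy-4-(triethylsilyloxy)-3-ArT-pent-1-ene | BrC(Br)=C[C@H](c1c(OCc2ccccc2)cc(OCc2ccccc2)cc1OCc1ccccc1)[C@@H](O[Si](CC)(CC)CC)C(OC)(OC)c1ccc(OCc2ccccc2)c(OCc2ccccc2)c1 | intermediate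
19 | lithium acetylide of the T-arm, (3R,4R)-5-ArC-5,5-dimethoxy-4-(triethylsilyloxy)-3-ArT-pent-1-yn-1-yllithium | [Li]C#C[C@H](c1c(OCc2ccccc2)cc(OCc2ccccc2)cc1OCc1ccccc1)[C@@H](O[Si](CC)(CC)CC)C(OC)(OC)c1ccc(OCc2ccccc2)c(OCc2ccccc2)c1 | intermediate, not isolated
20 | lithium ynolate of the T-arm | [Li]OC#C[C@H](c1c(OCc2ccccc2)cc(OCc2ccccc2)cc1OCc1ccccc1)[C@@H](O[Si](CC)(CC)CC)C(OC)(OC)c1ccc(OCc2ccccc2)c(OCc2ccccc2)c1 | intermediate, not isolated
21 | (3R,4R)-5-ArC-5,5-dimethoxy-4-(triethylsilyloxy)-3-ArT-1-(triisopropylsilyloxy)pent-1-yne | CC(C)[Si](OC#C[C@H](c1c(OCc2ccccc2)cc(OCc2ccccc2)cc1OCc1ccccc1)[C@@H](O[Si](CC)(CC)CC)C(OC)(OC)c1ccc(OCc2ccccc2)c(OCc2ccccc2)c1)(C(C)C)C(C)C | intermediate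
22 | 2-(T-arm)-3-(triisopropylsilyloxy)cyclobut-2-en-1-one | CC(C)[Si](OC4=C([C@H](c1c(OCc2ccccc2)cc(OCc2ccccc2)cc1OCc1ccccc1)[C@@H](O[Si](CC)(CC)CC)C(OC)(OC)c1ccc(OCc2ccccc2)c(OCc2ccccc2)c1)C(=O)C4)(C(C)C)C(C)C | intermediate
23 | (−)-catechin, (2S,3R) | O[C@@H]1Cc2c(O)cc(O)cc2O[C@H]1c1ccc(O)c(O)c1 | starting material
24 | 5,7,3',4'-tetra-O-benzyl-(−)-catechin | O[C@@H]1Cc2c(OCc3ccccc3)cc(OCc3ccccc3)cc2O[C@H]1c1ccc(OCc2ccccc2)c(OCc2ccccc2)c1 | intermediate
25 | 3,5,7,3',4'-penta-O-benzyl-(−)-catechin | c1ccccc1CO[C@@H]1Cc2c(OCc3ccccc3)cc(OCc3ccccc3)cc2O[C@H]1c1ccc(OCc2ccccc2)c(OCc2ccccc2)c1 | intermediate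
26 | 8-bromo-3,5,7,3',4'-penta-O-benzyl-(−)-catechin | Brc1c(OCc2ccccc2)cc(OCc2ccccc2)c2c1O[C@@H](c1ccc(OCc3ccccc3)c(OCc3ccccc3)c1)[C@H](OCc1ccccc1)C2 | intermediate
27 | ethyl 2-Fl-acetate | CCOC(=O)Cc1c(OCc2ccccc2)cc(OCc2ccccc2)c2c1O[C@@H](c1ccc(OCc3ccccc3)c(OCc3ccccc3)c1)[C@H](OCc1ccccc1)C2 | intermediate
28 | 2-Fl-acetic acid | OC(=O)Cc1c(OCc2ccccc2)cc(OCc2ccccc2)c2c1O[C@@H](c1ccc(OCc3ccccc3)c(OCc3ccccc3)c1)[C@H](OCc1ccccc1)C2 | intermediate
29 | 2-Fl-acetic pivalic anhydride | CC(C)(C)C(=O)OC(=O)Cc1c(OCc2ccccc2)cc(OCc2ccccc2)c2c1O[C@@H](c1ccc(OCc3ccccc3)c(OCc3ccccc3)c1)[C@H](OCc1ccccc1)C2 | intermediate, not isolated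
30 | (R)-4-benzyl-3-(2-Fl-acetyl)oxazolidin-2-one | O=C(Cc1c(OCc2ccccc2)cc(OCc2ccccc2)c2c1O[C@@H](c1ccc(OCc3ccccc3)c(OCc3ccccc3)c1)[C@H](OCc1ccccc1)C2)N1[C@H](Cc2ccccc2)COC1=O | intermediate
31 | dibutylboron Z-enolate of 30 | CCCCB(CCCC)O/C(=C\c1c(OCc2ccccc2)cc(OCc2ccccc2)c2c1O[C@@H](c1ccc(OCc3ccccc3)c(OCc3ccccc3)c1)[C@H](OCc1ccccc1)C2)N1[C@H](Cc2ccccc2)COC1=O | intermediate, not isolated
32 | (R)-4-benzyl-3-{(2R,3R)-4-ArC-3-hydroxy-4,4-dimethoxy-2-Fl-butanoyl}oxazolidin-2-one | O=C(N1[C@H](Cc2ccccc2)COC1=O)[C@H](c1c(OCc2ccccc2)cc(OCc2ccccc2)c2c1O[C@@H](c1ccc(OCc3ccccc3)c(OCc3ccccc3)c1)[C@H](OCc1ccccc1)C2)[C@@H](O)C(OC)(OC)c1ccc(OCc2ccccc2)c(OCc2ccccc2)c1 | intermediate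
33 | triethylsilyl ether of 32 | O=C(N1[C@H](Cc2ccccc2)COC1=O)[C@H](c1c(OCc2ccccc2)cc(OCc2ccccc2)c2c1O[C@@H](c1ccc(OCc3ccccc3)c(OCc3ccccc3)c1)[C@H](OCc1ccccc1)C2)[C@@H](O[Si](CC)(CC)CC)C(OC)(OC)c1ccc(OCc2ccccc2)c(OCc2ccccc2)c1 | intermediate
34 | (2S,3R)-4-ArC-4,4-dimethoxy-3-(triethylsilyloxy)-2-Fl-butan-1-ol | OC[C@H](c1c(OCc2ccccc2)cc(OCc2ccccc2)c2c1O[C@@H](c1ccc(OCc3ccccc3)c(OCc3ccccc3)c1)[C@H](OCc1ccccc1)C2)[C@@H](O[Si](CC)(CC)CC)C(OC)(OC)c1ccc(OCc2ccccc2)c(OCc2ccccc2)c1 | intermediate
35 | (2R,3R)-4-ArC-4,4-dimethoxy-3-(triethylsilyloxy)-2-Fl-butanal | O=C[C@H](c1c(OCc2ccccc2)cc(OCc2ccccc2)c2c1O[C@@H](c1ccc(OCc3ccccc3)c(OCc3ccccc3)c1)[C@H](OCc1ccccc1)C2)[C@@H](O[Si](CC)(CC)CC)C(OC)(OC)c1ccc(OCc2ccccc2)c(OCc2ccccc2)c1 | intermediate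
36 | (3R,4R)-5-ArC-1,1-dibromo-5,5-dimethoxy-4-(triethylsilyloxy)-3-Fl-pent-1-ene | BrC(Br)=C[C@H](c1c(OCc2ccccc2)cc(OCc2ccccc2)c2c1O[C@@H](c1ccc(OCc3ccccc3)c(OCc3ccccc3)c1)[C@H](OCc1ccccc1)C2)[C@@H](O[Si](CC)(CC)CC)C(OC)(OC)c1ccc(OCc2ccccc2)c(OCc2ccccc2)c1 | intermediate
37 | lithium acetylide of the M-arm, (3R,4R)-5-ArC-5,5-dimethoxy-4-(triethylsilyloxy)-3-Fl-pent-1-yn-1-yllithium | [Li]C#C[C@H](c1c(OCc2ccccc2)cc(OCc2ccccc2)c2c1O[C@@H](c1ccc(OCc3ccccc3)c(OCc3ccccc3)c1)[C@H](OCc1ccccc1)C2)[C@@H](O[Si](CC)(CC)CC)C(OC)(OC)c1ccc(OCc2ccccc2)c(OCc2ccccc2)c1 | intermediate, not isolated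
38 | lithium ynolate of the M-arm | [Li]OC#C[C@H](c1c(OCc2ccccc2)cc(OCc2ccccc2)c2c1O[C@@H](c1ccc(OCc3ccccc3)c(OCc3ccccc3)c1)[C@H](OCc1ccccc1)C2)[C@@H](O[Si](CC)(CC)CC)C(OC)(OC)c1ccc(OCc2ccccc2)c(OCc2ccccc2)c1 | intermediate, not isolated
39 | (3R,4R)-5-ArC-5,5-dimethoxy-4-(triethylsilyloxy)-3-Fl-1-(triisopropylsilyloxy)pent-1-yne | CC(C)[Si](OC#C[C@H](c1c(OCc2ccccc2)cc(OCc2ccccc2)c2c1O[C@@H](c1ccc(OCc3ccccc3)c(OCc3ccccc3)c1)[C@H](OCc1ccccc1)C2)[C@@H](O[Si](CC)(CC)CC)C(OC)(OC)c1ccc(OCc2ccccc2)c(OCc2ccccc2)c1)(C(C)C)C(C)C | intermediate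
40 | vinylketene, 2-(T-arm)-3-(triisopropylsilyloxy)buta-1,3-dien-1-one | C=C(O[Si](C(C)C)(C(C)C)C(C)C)C(=C=O)[C@H](c1c(OCc2ccccc2)cc(OCc2ccccc2)cc1OCc1ccccc1)[C@@H](O[Si](CC)(CC)CC)C(OC)(OC)c1ccc(OCc2ccccc2)c(OCc2ccccc2)c1 | intermediate, not isolated
41 | 2-(M-arm)-4-(T-arm)-3-(triisopropylsilyloxy)-4-[1-(triisopropylsilyloxy)vinyl]cyclobut-2-en-1-one, both epimers at C4 | O=C4C([C@H](c1c(OCc2ccccc2)cc(OCc2ccccc2)c2c1O[C@@H](c1ccc(OCc3ccccc3)c(OCc3ccccc3)c1)[C@H](OCc1ccccc1)C2)[C@@H](O[Si](CC)(CC)CC)C(OC)(OC)c1ccc(OCc2ccccc2)c(OCc2ccccc2)c1)=C(O[Si](C(C)C)(C(C)C)C(C)C)C4([C@H](c1c(OCc2ccccc2)cc(OCc2ccccc2)cc1OCc1ccccc1)[C@@H](O[Si](CC)(CC)CC)C(OC)(OC)c1ccc(OCc2ccccc2)c(OCc2ccccc2)c1)C(=C)O[Si](C(C)C)(C(C)C)C(C)C | intermediate, not isolated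
42 | dienylketene, 2-(M-arm)-4-(T-arm)-3,5-bis(triisopropylsilyloxy)hexa-1,3,5-trien-1-one, ketene and siloxyvinyl groups cis on the central double bond | O=C=C([C@H](c1c(OCc2ccccc2)cc(OCc2ccccc2)c2c1O[C@@H](c1ccc(OCc3ccccc3)c(OCc3ccccc3)c1)[C@H](OCc1ccccc1)C2)[C@@H](O[Si](CC)(CC)CC)C(OC)(OC)c1ccc(OCc2ccccc2)c(OCc2ccccc2)c1)/C(O[Si](C(C)C)(C(C)C)C(C)C)=C([C@H](c1c(OCc2ccccc2)cc(OCc2ccccc2)cc1OCc1ccccc1)[C@@H](O[Si](CC)(CC)CC)C(OC)(OC)c1ccc(OCc2ccccc2)c(OCc2ccccc2)c1)\C(=C)O[Si](C(C)C)(C(C)C)C(C)C | intermediate, not isolated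
43 | 2-(M-arm)-4-(T-arm)-3,5-bis(triisopropylsilyloxy)cyclohexa-2,4-dien-1-one | O=C4C([C@H](c1c(OCc2ccccc2)cc(OCc2ccccc2)c2c1O[C@@H](c1ccc(OCc3ccccc3)c(OCc3ccccc3)c1)[C@H](OCc1ccccc1)C2)[C@@H](O[Si](CC)(CC)CC)C(OC)(OC)c1ccc(OCc2ccccc2)c(OCc2ccccc2)c1)=C(O[Si](C(C)C)(C(C)C)C(C)C)C([C@H](c1c(OCc2ccccc2)cc(OCc2ccccc2)cc1OCc1ccccc1)[C@@H](O[Si](CC)(CC)CC)C(OC)(OC)c1ccc(OCc2ccccc2)c(OCc2ccccc2)c1)=C(O[Si](C(C)C)(C(C)C)C(C)C)C4 | intermediate, not isolated
44 | 2-(M-arm)-4-(T-arm)-3,5-bis(triisopropylsilyloxy)phenol (ring A of M; O5 free, O1 and O7 silylated) | Oc4cc(O[Si](C(C)C)(C(C)C)C(C)C)c([C@H](c1c(OCc2ccccc2)cc(OCc2ccccc2)cc1OCc1ccccc1)[C@@H](O[Si](CC)(CC)CC)C(OC)(OC)c1ccc(OCc2ccccc2)c(OCc2ccccc2)c1)c(O[Si](C(C)C)(C(C)C)C(C)C)c4[C@H](c1c(OCc2ccccc2)cc(OCc2ccccc2)c2c1O[C@@H](c1ccc(OCc3ccccc3)c(OCc3ccccc3)c1)[C@H](OCc1ccccc1)C2)[C@@H](O[Si](CC)(CC)CC)C(OC)(OC)c1ccc(OCc2ccccc2)c(OCc2ccccc2)c1 | intermediate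
45 | 2-(M-arm)-4-(T-arm)-3,5-bis(triisopropylsilyloxy)phenyl pivalate | CC(C)(C)C(=O)Oc4cc(O[Si](C(C)C)(C(C)C)C(C)C)c([C@H](c1c(OCc2ccccc2)cc(OCc2ccccc2)cc1OCc1ccccc1)[C@@H](O[Si](CC)(CC)CC)C(OC)(OC)c1ccc(OCc2ccccc2)c(OCc2ccccc2)c1)c(O[Si](C(C)C)(C(C)C)C(C)C)c4[C@H](c1c(OCc2ccccc2)cc(OCc2ccccc2)c2c1O[C@@H](c1ccc(OCc3ccccc3)c(OCc3ccccc3)c1)[C@H](OCc1ccccc1)C2)[C@@H](O[Si](CC)(CC)CC)C(OC)(OC)c1ccc(OCc2ccccc2)c(OCc2ccccc2)c1 | intermediate
46 | 3,5-dihydroxy-2-[M-arm(OH)]-4-[T-arm(OH)]phenyl pivalate | CC(C)(C)C(=O)Oc4cc(O)c([C@H](c1c(OCc2ccccc2)cc(OCc2ccccc2)cc1OCc1ccccc1)[C@@H](O)C(OC)(OC)c1ccc(OCc2ccccc2)c(OCc2ccccc2)c1)c(O)c4[C@H](c1c(OCc2ccccc2)cc(OCc2ccccc2)c2c1O[C@@H](c1ccc(OCc3ccccc3)c(OCc3ccccc3)c1)[C@H](OCc1ccccc1)C2)[C@@H](O)C(OC)(OC)c1ccc(OCc2ccccc2)c(OCc2ccccc2)c1 | intermediate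
47 | 3,5-dihydroxy-2-(M-arm')-4-(T-arm')phenyl pivalate | CC(C)(C)C(=O)Oc4cc(O)c([C@H](c1c(O)cc(O)cc1O)[C@@H](O)C(OC)(OC)c1ccc(O)c(O)c1)c(O)c4[C@H](c1c(O)cc(O)c2c1O[C@@H](c1ccc(O)c(O)c1)[C@H](O)C2)[C@@H](O)C(OC)(OC)c1ccc(O)c(O)c1 | intermediate
48 | 5-O-pivaloyl derivative of the target (pivalate on O5 of unit M) | Oc1cc(O)c2c(c1)O[C@]1(c3ccc(O)c(O)c3)Oc3cc(OC(=O)C(C)(C)C)c4c(c3[C@H]2[C@H]1O)O[C@@]1(c2ccc(O)c(O)c2)Oc2cc(O)c3c(c2[C@@H]4[C@H]1O)O[C@@H](c1ccc(O)c(O)c1)[C@H](O)C3 | intermediate
49 | CNP0276052.6 | Oc1cc(O)c2c(c1)O[C@]1(c3ccc(O)c(O)c3)Oc3cc(O)c4c(c3[C@H]2[C@H]1O)O[C@@]1(c2ccc(O)c(O)c2)Oc2cc(O)c3c(c2[C@@H]4[C@H]1O)O[C@@H](c1ccc(O)c(O)c1)[C@H](O)C3 | target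

## Step count and least certain steps

Total: 33 steps (3 to aldehyde 4, 12 from 5 to cyclobutenone 22, 12 from 23 to alkyne 39, the key step, 5 after it). Longest linear sequence: 18 steps (steps 16 to 33, from 23).

**Step 28 (key step).** The most likely failure is steric retardation of the bimolecular [2+2]. The vinylketene then simply recloses, the siloxyalkyne is lost on prolonged heating by 1,3-silyl shift to a silylketene, and any phenol formed is acylated by surviving ketene. Fallback: exchange the roles of the two halves, so that the alkyne carbon that makes the first C–C bond carries the more flexible ArT arm. The fallback sets out from 39 and 21. Alkyne 39 is treated with ketene to give the M-arm cyclobutenone F1, which is heated with 21 to give the isomeric hub phenol F2, now with free O7–H and silylated O1 and O5. Benzylation of O7 (BnBr, K2CO3) gives the benzyl ether F3, buffered Bu4NF gives the desilylated diphenol F4, and the less hindered O5 (one ortho arm against two for O1) is pivaloylated selectively to the pivalate F5. Hydrogenolysis of all benzyl ethers comes back to the route at 47.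

**Steps 9 and 22 (aldol).** The hindered boron enolate may add too slowly to the neopentyl-type aldehyde, so that retro-aldol on work-up and ionisation of the benzylic ketal by the boron triflate erode yield and selectivity. Fallback, set out from 2 and 12: SeO2 oxidation of 2 gives the arylglyoxal F6, whose aldehyde is flanked by a planar carbonyl instead of a quaternary ketal. The boron enolate 13 adds to it to give the ketol F7, Et3SiOTf gives the silyl ether F8, and MeOSiMe3 with catalytic Me3SiOTf at −78 °C converts the ketone into the dimethyl ketal, returning to the route at 15. The same detour serves 30 and 33.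

**Steps 12–13 and 25–26 (α-aryl aldehyde).** Enolisation of the aldehyde can epimerise C4 or eliminate the β-silyloxy group during oxidation and olefination. Fallback, set out from 15: LiOH/H2O2 gives the acid F9, Me3SiCHN2 in MeOH gives the methyl ester F10, and Kowalski ester homologation (CH2Br2 and lithium 2,2,6,6-tetramethylpiperidide, then LiN(SiMe3)2, then n-BuLi) gives ynolate 20 directly. Silylation in the same flask comes back to the route at 21, with no aldehyde on the way. The same applies from 33 to 39.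

**Step 19 (and step 6).** Oxidative addition and transmetalation at the di-ortho-oxygenated bromide may be slow, and protodebromination then takes over. Fallback, set out from 26: Br/Li exchange with t-BuLi at −78 °C, opening of ethylene oxide by the aryllithium with BF3·OEt2 to the arylethanol F11, and oxidation with TEMPO and PhI(OAc)2 in aqueous MeCN, which comes back to the route at 28.

**Step 31 (hydrogenolysis).** The benzylic C–OMe bonds of the ketals may be hydrogenolysed along with the benzyl ethers, or the ketals may be lost once the para-hydroxyl groups are free and before ring closure. Fallback, set out from 46: BCl3 with pentamethylbenzene at −78 °C cleaves the benzyl ethers by Lewis acid with a cation scavenger. The ketals ionise in the same flask and are trapped by the liberated phenols on methanolic quench, which comes back to the route at 48 with no new compound on the way (F0).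

**Step 33 (deacylation).** Phenoxide oxidation by traces of oxygen and base-induced epimerisation at C2 of unit B may outrun cleavage of the hindered pivalate. Fallback, set out from 44: acylation of O5 with levulinic acid (N,N'-dicyclohexylcarbodiimide, DMAP) gives the levulinate F12; buffered Bu4NF gives the desilylated levulinate F13; hydrogenolysis gives the polyphenol levulinate F14; PPTS closes both ketals to the 5-O-levulinoyl target F15. Hydrazine acetate in MeOH then removes the levulinate near neutrality and comes back to the route at 49.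

## Further compounds

F1 | step 28 | 2-(M-arm)-3-(triisopropylsilyloxy)cyclobut-2-en-1-one | CC(C)[Si](OC4=C([C@H](c1c(OCc2ccccc2)cc(OCc2ccccc2)c2c1O[C@@H](c1ccc(OCc3ccccc3)c(OCc3ccccc3)c1)[C@H](OCc1ccccc1)C2)[C@@H](O[Si](CC)(CC)CC)C(OC)(OC)c1ccc(OCc2ccccc2)c(OCc2ccccc2)c1)C(=O)C4)(C(C)C)C(C)C
F2 | step 28 | 2-(T-arm)-4-(M-arm)-3,5-bis(triisopropylsilyloxy)phenol (O7 free, O1 and O5 silylated) | Oc4cc(O[Si](C(C)C)(C(C)C)C(C)C)c([C@H](c1c(OCc2ccccc2)cc(OCc2ccccc2)c2c1O[C@@H](c1ccc(OCc3ccccc3)c(OCc3ccccc3)c1)[C@H](OCc1ccccc1)C2)[C@@H](O[Si](CC)(CC)CC)C(OC)(OC)c1ccc(OCc2ccccc2)c(OCc2ccccc2)c1)c(O[Si](C(C)C)(C(C)C)C(C)C)c4[C@H](c1c(OCc2ccccc2)cc(OCc2ccccc2)cc1OCc1ccccc1)[C@@H](O[Si](CC)(CC)CC)C(OC)(OC)c1ccc(OCc2ccccc2)c(OCc2ccccc2)c1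
F3 | step 28 | O7-benzyl ether of F2 | c1ccccc1COc4cc(O[Si](C(C)C)(C(C)C)C(C)C)c([C@H](c1c(OCc2ccccc2)cc(OCc2ccccc2)c2c1O[C@@H](c1ccc(OCc3ccccc3)c(OCc3ccccc3)c1)[C@H](OCc1ccccc1)C2)[C@@H](O[Si](CC)(CC)CC)C(OC)(OC)c1ccc(OCc2ccccc2)c(OCc2ccccc2)c1)c(O[Si](C(C)C)(C(C)C)C(C)C)c4[C@H](c1c(OCc2ccccc2)cc(OCc2ccccc2)cc1OCc1ccccc1)[C@@H](O[Si](CC)(CC)CC)C(OC)(OC)c1ccc(OCc2ccccc2)c(OCc2ccccc2)c1
F4 | step 28 | 5-(benzyloxy)-4-[M-arm(OH)]-2-[T-arm(OH)]benzene-1,3-diol numbered so that O5 and O1 of unit M are the free phenols | c1ccccc1COc4cc(O)c([C@H](c1c(OCc2ccccc2)cc(OCc2ccccc2)c2c1O[C@@H](c1ccc(OCc3ccccc3)c(OCc3ccccc3)c1)[C@H](OCc1ccccc1)C2)[C@@H](O)C(OC)(OC)c1ccc(OCc2ccccc2)c(OCc2ccccc2)c1)c(O)c4[C@H](c1c(OCc2ccccc2)cc(OCc2ccccc2)cc1OCc1ccccc1)[C@@H](O)C(OC)(OC)c1ccc(OCc2ccccc2)c(OCc2ccccc2)c1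
F5 | step 28 | O5-pivalate of F4 | c1ccccc1COc4cc(OC(=O)C(C)(C)C)c([C@H](c1c(OCc2ccccc2)cc(OCc2ccccc2)c2c1O[C@@H](c1ccc(OCc3ccccc3)c(OCc3ccccc3)c1)[C@H](OCc1ccccc1)C2)[C@@H](O)C(OC)(OC)c1ccc(OCc2ccccc2)c(OCc2ccccc2)c1)c(O)c4[C@H](c1c(OCc2ccccc2)cc(OCc2ccccc2)cc1OCc1ccccc1)[C@@H](O)C(OC)(OC)c1ccc(OCc2ccccc2)c(OCc2ccccc2)c1
F6 | step 9 | 2-[3,4-bis(benzyloxy)phenyl]-2-oxoacetaldehyde | O=CC(=O)c1ccc(OCc2ccccc2)c(OCc2ccccc2)c1
F7 | step 9 | (R)-4-benzyl-3-{(2R,3R)-4-ArC-3-hydroxy-4-oxo-2-ArT-butanoyl}oxazolidin-2-one | O=C(N1[C@H](Cc2ccccc2)COC1=O)[C@H](c1c(OCc2ccccc2)cc(OCc2ccccc2)cc1OCc1ccccc1)[C@@H](O)C(=O)c1ccc(OCc2ccccc2)c(OCc2ccccc2)c1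
F8 | step 9 | triethylsilyl ether of F7 | O=C(N1[C@H](Cc2ccccc2)COC1=O)[C@H](c1c(OCc2ccccc2)cc(OCc2ccccc2)cc1OCc1ccccc1)[C@@H](O[Si](CC)(CC)CC)C(=O)c1ccc(OCc2ccccc2)c(OCc2ccccc2)c1
F9 | step 12 | (2R,3R)-4-ArC-4,4-dimethoxy-3-(triethylsilyloxy)-2-ArT-butanoic acid | OC(=O)[C@H](c1c(OCc2ccccc2)cc(OCc2ccccc2)cc1OCc1ccccc1)[C@@H](O[Si](CC)(CC)CC)C(OC)(OC)c1ccc(OCc2ccccc2)c(OCc2ccccc2)c1
F10 | step 12 | methyl ester of F9 | COC(=O)[C@H](c1c(OCc2ccccc2)cc(OCc2ccccc2)cc1OCc1ccccc1)[C@@H](O[Si](CC)(CC)CC)C(OC)(OC)c1ccc(OCc2ccccc2)c(OCc2ccccc2)c1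
F11 | step 19 | 2-Fl-ethan-1-ol | OCCc1c(OCc2ccccc2)cc(OCc2ccccc2)c2c1O[C@@H](c1ccc(OCc3ccccc3)c(OCc3ccccc3)c1)[C@H](OCc1ccccc1)C2
F0 | step 31 | none | none
F12 | step 33 | 2-(M-arm)-4-(T-arm)-3,5-bis(triisopropylsilyloxy)phenyl levulinate | CC(=O)CCC(=O)Oc4cc(O[Si](C(C)C)(C(C)C)C(C)C)c([C@H](c1c(OCc2ccccc2)cc(OCc2ccccc2)cc1OCc1ccccc1)[C@@H](O[Si](CC)(CC)CC)C(OC)(OC)c1ccc(OCc2ccccc2)c(OCc2ccccc2)c1)c(O[Si](C(C)C)(C(C)C)C(C)C)c4[C@H](c1c(OCc2ccccc2)cc(OCc2ccccc2)c2c1O[C@@H](c1ccc(OCc3ccccc3)c(OCc3ccccc3)c1)[C@H](OCc1ccccc1)C2)[C@@H](O[Si](CC)(CC)CC)C(OC)(OC)c1ccc(OCc2ccccc2)c(OCc2ccccc2)c1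
F13 | step 33 | 3,5-dihydroxy-2-[M-arm(OH)]-4-[T-arm(OH)]phenyl levulinate | CC(=O)CCC(=O)Oc4cc(O)c([C@H](c1c(OCc2ccccc2)cc(OCc2ccccc2)cc1OCc1ccccc1)[C@@H](O)C(OC)(OC)c1ccc(OCc2ccccc2)c(OCc2ccccc2)c1)c(O)c4[C@H](c1c(OCc2ccccc2)cc(OCc2ccccc2)c2c1O[C@@H](c1ccc(OCc3ccccc3)c(OCc3ccccc3)c1)[C@H](OCc1ccccc1)C2)[C@@H](O)C(OC)(OC)c1ccc(OCc2ccccc2)c(OCc2ccccc2)c1
F14 | step 33 | 3,5-dihydroxy-2-(M-arm')-4-(T-arm')phenyl levulinate | CC(=O)CCC(=O)Oc4cc(O)c([C@H](c1c(O)cc(O)cc1O)[C@@H](O)C(OC)(OC)c1ccc(O)c(O)c1)c(O)c4[C@H](c1c(O)cc(O)c2c1O[C@@H](c1ccc(O)c(O)c1)[C@H](O)C2)[C@@H](O)C(OC)(OC)c1ccc(O)c(O)c1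
F15 | step 33 | 5-O-levulinoyl derivative of the target (levulinate on O5 of unit M) | Oc1cc(O)c2c(c1)O[C@]1(c3ccc(O)c(O)c3)Oc3cc(OC(=O)CCC(C)=O)c4c(c3[C@H]2[C@H]1O)O[C@@]1(c2ccc(O)c(O)c2)Oc2cc(O)c3c(c2[C@@H]4[C@H]1O)O[C@@H](c1ccc(O)c(O)c1)[C@H](O)C3
A1 | alternative 1 | ring-E methyl ketal with a free 2,4,6-trihydroxyphenyl group on T-C4, units M and B benzylated and doubly linked | CO[C@]1(c2ccc(OCc5ccccc5)c(OCc5ccccc5)c2)Oc3cc(OCc5ccccc5)c4c(c3[C@H](c2c(O)cc(O)cc2O)[C@H]1OCc5ccccc5)O[C@@]1(c2ccc(OCc5ccccc5)c(OCc5ccccc5)c2)Oc2cc(OCc5ccccc5)c3c(c2[C@@H]4[C@H]1OCc5ccccc5)O[C@@H](c1ccc(OCc5ccccc5)c(OCc5ccccc5)c1)[C@H](OCc5ccccc5)C3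
A2 | alternative 2 | hub bis(2-aryl-4H-chromene) with ring E and ring C of M closed as enol ethers | c5ccccc5COc1ccc(cc1OCc5ccccc5)C1=C[C@@H](c2c(O[Si](C)(C)C(C)(C)C)cc(OCc5ccccc5)cc2OCc5ccccc5)c2c(O1)cc(OCc5ccccc5)c3c2OC(c2ccc(OCc5ccccc5)c(OCc5ccccc5)c2)=C[C@H]3c2c(O[Si](C)(C)C(C)(C)C)cc(OCc5ccccc5)c3c2O[C@@H](c2ccc(OCc5ccccc5)c(OCc5ccccc5)c2)[C@H](OCc5ccccc5)C3
A3 | alternative 3 | dodeca-O-benzyl derivative of the target with free hydroxyl on T-C3 | c5ccccc5COc1cc(OCc5ccccc5)c2c(c1)O[C@]1(c3ccc(OCc5ccccc5)c(OCc5ccccc5)c3)Oc3cc(OCc5ccccc5)c4c(c3[C@H]2[C@H]1O)O[C@@]1(c2ccc(OCc5ccccc5)c(OCc5ccccc5)c2)Oc2cc(OCc5ccccc5)c3c(c2[C@@H]4[C@H]1OCc5ccccc5)O[C@@H](c1ccc(OCc5ccccc5)c(OCc5ccccc5)c1)[C@H](OCc5ccccc5)C3
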